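A direct plan would start from the aromatic ring and dearomatise it late.
It would make the 5,7-dihydroxy-4-phenyl-dihydrocoumarin A1 by carbene-catalysed annulation, acylate C-8 to the tigloyl ketone A2, and alkylate C-6 reductively with the pinene-derived cyclobutane aldehyde A3 to the phenol A4.
A Pd-catalysed allylic dearomatisation would then prenylate C-6 (dienone A5), and water with a chiral amine would open the lactone so that the freed oxygen closes the pyranone onto the tigloyl group.
Weakest: the dearomatising prenylation would have to create the quaternary C-6 on a flat, fully substituted ring, with only a remote phenyl group and a ligand to tell the faces apart, against O-allylation.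
Weak: the last step would have to pick one of two flanking oxygens and set C-2 and C-3 in the final operation, the cis pair resting on a kinetic protonation next to a carbonyl in basic medium.
Weak: the Lewis-acid tigloylation of A1 would expose two free ring positions, the lactone and an enone prone to early closure to AlCl3.

**Retrosynthetic overview**
C-5/C-6/C-7 of the carbocycle (ring B) form a 2,2-dialkylmalonyl unit, and C-4a/C-8a/C-8 are the α-, β- and γ-carbons of a 6-methyl-2,3-dihydropyran-4-one (ring A). Ring B is therefore cut at C-7–C-8 and C-4a–C-5 and closed last, by γ-acylation and Dieckmann cyclisation of the pyranone with a malonyl half-ester chloride; no arene is made or dearomatised.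
Ring A is built first (syn-aldol, ynone, 6-endo cyclisation), so O-1–C-8a, C-2 and C-3 exist before ring B and no choice between two oxygens arises.
C-6 is set on the open-chain malonate by phase-transfer prenylation; which carboxyl is the chloride and which the ester decides which becomes C-7 and which C-5. The cyclobutane is bought as (−)-verbenone.
The benzylic centre is added last by carbene-catalysed union of the bicyclic core with cinnamaldehyde at C-8, its only free nucleophilic carbon.

Key step: step 13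

Assumption: the sense of induction in the two catalyst-controlled steps (11 and 14) is taken from the closest analogues; should either prove opposite on these substrates, the antipodal catalyst is used and nothing else changes. Trione-type compounds are drawn as the enol tautomer of the target.

Step 1
Reactants: 1 (S)-4-benzyl-3-propanoyl-1,3-oxazolidin-2-one; 2 acetaldehyde
Product: 3 (4S)-4-benzyl-3-[(2S,3R)-3-hydroxy-2-methylbutanoyl]-1,3-oxazolidin-2-one
Conditions: Bu2BOTf (1.1 equiv), iPr2NEt (1.3 equiv), CH2Cl2, 0 °C; 2 (3 equiv), −78 → 0 °C; MeOH, pH 7 buffer, 30% H2O2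
Reagents that add atoms: none
Why: Evans syn-aldol reaction, in which the Z-boron enolate reacts through a chair transition state whose face is fixed by the benzyl group of the auxiliary, setting the future C-3 (S) and C-2 (R) in the syn relationship that becomes the cis-2,3-dimethyl pair.

Step 2
Reactants: 3 (4S)-4-benzyl-3-[(2S,3R)-3-hydroxy-2-methylbutanoyl]-1,3-oxazolidin-2-one
Product: 4 (2S,3R)-3-hydroxy-N-methoxy-N,2-dimethylbutanamide
Conditions: MeONHMe·HCl (3 equiv), AlMe3 (3 equiv), CH2Cl2, −20 → 0 °C; cold dilute aq. HCl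
Reagents that add atoms: N,O-dimethylhydroxylamine hydrochloride CNOC.Cl
Why: Aluminium amide transamidation of the β-hydroxy imide (Weinreb amide formation), in which the free hydroxyl directs attack to the exocyclic carbonyl and the α-centre is not enolised.

Step 3
Reactants: 4 (2S,3R)-3-hydroxy-N-methoxy-N,2-dimethylbutanamide; 5 prop-1-yn-1-ylmagnesium bromide
Product: 6 (2R,3S)-2-hydroxy-3-methylhept-5-yn-4-one
Conditions: 5 (3 equiv, 0.5 M in THF), THF, −20 → 0 °C; sat. aq. NH4Cl
Reagents that add atoms: none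
Why: Weinreb ketone synthesis, in which one equivalent of Grignard reagent forms the magnesium alkoxide, the chelated tetrahedral adduct prevents over-addition, and the α-centre is kept because the ketone is set free only on work-up.

Step 4
Reactants: 6 (2R,3S)-2-hydroxy-3-methylhept-5-yn-4-one
Product: 7 (2R,3S)-2,3,6-trimethyl-2,3-dihydro-4H-pyran-4-one (cis)
Conditions: AgOTf (5 mol%), CH2Cl2, 25 °C, dark
Reagents that add atoms: none
Why: Silver-catalysed 6-endo-dig oxa-cyclisation of a β-hydroxy ynone (intramolecular oxa-Michael addition to the activated alkyne) under neutral conditions, so neither the carbinol centre (its C–O bond is untouched) nor the α-centre is disturbed.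

Step 5
Reactants: 8 3-tert-butoxy-3-oxopropanoic acid; 9 2,2-diphenylethanol
Product: 10 tert-butyl 2,2-diphenylethyl propanedioate
Conditions: DCC (1.1 equiv), DMAP (5 mol%), CH2Cl2, 0 → 25 °C
Reagents that add atoms: none
Why: Steglich esterification gives a mixed malonate whose two ester groups differ enough in size for ion-pair recognition in step 11 and can be told apart chemically (tert-butyl cleaved by silyl triflate, the primary ester kept as acyl donor).

Step 6
Reactants: 11 (1S,5S)-(−)-verbenone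
Product: 12 (1S,3R)-3-acetyl-2,2-dimethylcyclobutane-1-carboxylic acid (cis)
Conditions: RuCl3·xH2O (2 mol%), NaIO4 (4.2 equiv), CCl4/MeCN/H2O, 25 °C
Reagents that add atoms: sodium periodate [Na+].[O-]I(=O)(=O)=O; water O
Why: RuO4-mediated oxidative cleavage of the enone C=C with loss of one carbon as CO2 from the α-keto acid, both stereocentres coming unchanged from the pinane skeleton.

Step 7
Reactants: 12 (1S,3R)-3-acetyl-2,2-dimethylcyclobutane-1-carboxylic acid
Product: 13 (1S,3S)-2,2-dimethyl-3-(prop-1-en-2-yl)cyclobutane-1-carboxylic acid (cis)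
Conditions: Ph3PCH3Br (2.5 equiv), KOtBu (2.4 equiv), THF, 0 → 25 °C; then aq. citric acid
Reagents that add atoms: methyltriphenylphosphonium bromide C[P+](c1ccccc1)(c1ccccc1)c1ccccc1.[Br-]
Why: Wittig methylenation of the methyl ketone with the acid masked as its carboxylate, the cis-1,3 arrangement being the more stable one and retained.

Step 8
Reactants: 13 (1S,3S)-2,2-dimethyl-3-(prop-1-en-2-yl)cyclobutane-1-carboxylic acid
Product: 14 [(1S,3S)-2,2-dimethyl-3-(prop-1-en-2-yl)cyclobutyl]methanol (cis)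
Conditions: LiAlH4 (1.5 equiv), THF, 0 → 25 °C; H2O, 15% aq. NaOH
Reagents that add atoms: none
Why: Hydride reduction of the acid to the primary alcohol, which leaves the 1,1-disubstituted alkene and both ring stereocentres untouched.

Step 9
Reactants: 14 [(1S,3S)-2,2-dimethyl-3-(prop-1-en-2-yl)cyclobutyl]methanol
Product: 15 (1S,3S)-1-(iodomethyl)-2,2-dimethyl-3-(prop-1-en-2-yl)cyclobutane
Conditions: PPh3 (1.2 equiv), I2 (1.2 equiv), imidazole (1.5 equiv), CH2Cl2, 0 → 25 °C
Reagents that add atoms: iodine II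
Why: Appel iodination through the alkoxyphosphonium salt under buffered conditions, an SN2 displacement at the primary carbon that avoids a cyclobutylcarbinyl cation and its ring expansion.

Step 10
Reactants: 10 tert-butyl 2,2-diphenylethyl propanedioate; 15 (1S,3S)-1-(iodomethyl)-2,2-dimethyl-3-(prop-1-en-2-yl)cyclobutane
Product: 16 1-tert-butyl 3-(2,2-diphenylethyl) 2-{[(1R,3S)-2,2-dimethyl-3-(prop-1-en-2-yl)cyclobutyl]methyl}propanedioate (both C-2 epimers)
Conditions: 10 (1.5 equiv), NaH (1.4 equiv), DMF, 0 °C; then 15, 60 °C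
Reagents that add atoms: none
Why: Malonic ester alkylation (SN2) of the β-branched primary iodide, with excess malonate suppressing dialkylation; the new C-2 centre needs no control because it is enolised in the next step.

Step 11
Reactants: 16 1-tert-butyl 3-(2,2-diphenylethyl) 2-{[(1R,3S)-2,2-dimethyl-3-(prop-1-en-2-yl)cyclobutyl]methyl}propanedioate; 17 1-bromo-3-methylbut-2-ene
Product: 18 1-tert-butyl 3-(2,2-diphenylethyl) (2S)-2-{[(1R,3S)-2,2-dimethyl-3-(prop-1-en-2-yl)cyclobutyl]methyl}-2-(3-methylbut-2-en-1-yl)propanedioate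
Conditions: 17 (3 equiv), (R,R)-2,6-bis(3,4,5-trifluorophenyl)-3,3',5,5'-tetrahydro-4,4'-spirobi[dinaphtho[2,1-c:1',2'-e]azepin]-4-ium bromide (5 mol%), 50% aq. KOH (5 equiv), toluene, −40 °C
Reagents that add atoms: none
Why: Asymmetric phase-transfer alkylation of an α-monosubstituted mixed malonate, in which the enolate travels into toluene as a tight ion pair with the chiral spiro ammonium ion that tells its faces apart through the size difference of the two ester groups, so that SN2 attack on the allylic bromide sets the quaternary carbon (future C-6) before any ring exists.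

Step 12
Reactants: 18 1-tert-butyl 3-(2,2-diphenylethyl) (2S)-2-{[(1R,3S)-2,2-dimethyl-3-(prop-1-en-2-yl)cyclobutyl]methyl}-2-(3-methylbut-2-en-1-yl)propanedioate
Product: 19 (2R)-2-{[(1R,3S)-2,2-dimethyl-3-(prop-1-en-2-yl)cyclobutyl]methyl}-3-(2,2-diphenylethoxy)-2-(3-methylbut-2-en-1-yl)-3-oxopropanoic acid
Conditions: TMSOTf (2 equiv), 2,6-lutidine (3 equiv), CH2Cl2, 0 °C; then pH 4 aq. buffer
Reagents that add atoms: none
Why: Buffered silyl triflate cleavage of the tert-butyl ester (O-silylation, loss of isobutene, hydrolysis of the silyl ester on work-up) frees only the carboxyl that will become C-7 and uses no protic acid, so the prenyl and isopropenyl groups and the cyclobutane are not ionised.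

Step 13
Reactants: 19 (2R)-2-{[(1R,3S)-2,2-dimethyl-3-(prop-1-en-2-yl)cyclobutyl]methyl}-3-(2,2-diphenylethoxy)-2-(3-methylbut-2-en-1-yl)-3-oxopropanoic acid; 7 (2R,3S)-2,3,6-trimethyl-2,3-dihydro-4H-pyran-4-one
Product: 22 (2R,3S,6R)-6-{[(1R,3S)-2,2-dimethyl-3-(prop-1-en-2-yl)cyclobutyl]methyl}-4-hydroxy-2,3-dimethyl-6-(3-methylbut-2-en-1-yl)-2H-chromene-5,7(3H,6H)-dione, via acid chloride 20 (not isolated), via diketo ester 21 (not isolated)
Conditions: 19, 1-chloro-N,N,2-trimethylprop-1-en-1-amine (1.1 equiv), CH2Cl2, 0 → 25 °C; separately 7 (2.3 equiv), LiHMDS (2.2 equiv), THF, −78 °C; add the solution of 20, −78 → 25 °C, then 45 °C; 10% aq. citric acid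
Reagents that add atoms: none
Why: γ-Deprotonation of 7 gives the lithium dienolate (the C-3 hydrogen is tertiary and flanked by two methyl groups, and the slight excess of ketone lets any cross-conjugated enolate equilibrate to the extended one), which is C-acylated at its γ-carbon (future C-8) by 20; the second equivalent of dienolate turns the resulting vinylogous β-diketone 21 into its enolate, whose C-4a (the pyranone α-carbon) attacks the remaining diphenylethyl ester in a Dieckmann-type Claisen cyclisation and expels the alkoxide. The closest known reaction types are the γ-acylation of 6-methyl-dioxinone and 6-methyl-pyranone dienolates with acid chlorides and the Claisen cyclisation of 3,5-dioxo esters to cyclohexane-1,3,5-triones. Ring B closes 6-exo-trig through the C-4a–C-5 bond after the intermolecular C-7–C-8 bond, and because ring A is already in place O-1 sits on C-8a by construction. No stereocentre is formed: C-6 is carried in from 19, its configuration in the ring is fixed by which carboxyl is the chloride (C-7) and which the ester (C-5), and C-2/C-3 are spectators as long as C-3 is not enolised. The step needs γ- over α'-deprotonation, C- over O-acylation and closure through C-4a; the last is secured by geometry (attack through C-8 would give a four-membered ring, through oxygen an eight-membered one) and by the stability of the fully conjugated trione enolate, which makes the cyclisation irreversible.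

Step 14
Reactants: 22 (2R,3S,6R)-6-{[(1R,3S)-2,2-dimethyl-3-(prop-1-en-2-yl)cyclobutyl]methyl}-4-hydroxy-2,3-dimethyl-6-(3-methylbut-2-en-1-yl)-2H-chromene-5,7(3H,6H)-dione; 23 (E)-cinnamaldehyde
Product: 25 (3S)-3-[(2R,3S,6R)-6-{[(1R,3S)-2,2-dimethyl-3-(prop-1-en-2-yl)cyclobutyl]methyl}-4-hydroxy-2,3-dimethyl-6-(3-methylbut-2-en-1-yl)-5,7-dioxo-3,5,6,7-tetrahydro-2H-chromen-8-yl]-3-phenylpropanoic acid, via enol lactone 24 (not isolated)
Conditions: 23 (1.5 equiv), (5aS,10bR)-2-mesityl-5a,10b-dihydro-4H,6H-indeno[2,1-b][1,2,4]triazolo[4,3-d][1,4]oxazin-2-ium chloride (10 mol%), iPr2NEt (1.5 equiv), 3,3',5,5'-tetra-tert-butyldiphenoquinone (1.2 equiv), THF, 25 °C; then H2O/THF, 25 °C; 10% aq. citric acid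
Reagents that add atoms: water O
Why: Oxidative carbene catalysis turns 23 into the α,β-unsaturated acyl azolium, the enol of 22 adds through C-8 (its only unsubstituted nucleophilic carbon; Michael or Coates–Claisen-type pathway, as known for cyclic 1,3-dicarbonyl compounds and 4-hydroxycoumarins), acylation of O-7 releases the carbene as 24 with the benzylic centre set S by the catalyst-shielded face of the acyl azolium, and water with the amine opens this vinylogous anhydride to the acid.

**Compound list**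
1 | (S)-4-benzyl-3-propanoyl-1,3-oxazolidin-2-one | CCC(=O)N1[C@@H](Cc2ccccc2)COC1=O | starting material
2 | acetaldehyde | CC=O | starting material
3 | (4S)-4-benzyl-3-[(2S,3R)-3-hydroxy-2-methylbutanoyl]-1,3-oxazolidin-2-one | O=C(N1[C@@H](Cc2ccccc2)COC1=O)[C@@H](C)[C@@H](C)O | intermediate
4 | (2S,3R)-3-hydroxy-N-methoxy-N,2-dimethylbutanamide | CON(C)C(=O)[C@@H](C)[C@@H](C)O | intermediate
5 | prop-1-yn-1-ylmagnesium bromide | CC#C[Mg]Br | starting material
6 | (2R,3S)-2-hydroxy-3-methylhept-5-yn-4-one | CC#CC(=O)[C@@H](C)[C@@H](C)O | intermediate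
7 | (2R,3S)-2,3,6-trimethyl-2,3-dihydro-4H-pyran-4-one (cis) | O=C1[C@@H](C)[C@@H](C)OC(C)=C1 | intermediate
8 | 3-tert-butoxy-3-oxopropanoic acid (mono-tert-butyl malonate) | CC(C)(C)OC(=O)CC(=O)O | starting material
9 | 2,2-diphenylethanol | OCC(c1ccccc1)c1ccccc1 | starting material
10 | tert-butyl 2,2-diphenylethyl propanedioate | CC(C)(C)OC(=O)CC(=O)OCC(c1ccccc1)c1ccccc1 | intermediate
11 | (1S,5S)-(−)-verbenone | CC1=CC(=O)[C@H]2C[C@@H]1C2(C)C | starting material
12 | (1S,3R)-3-acetyl-2,2-dimethylcyclobutane-1-carboxylic acid (cis) | CC(=O)[C@@H]1C[C@H](C(=O)O)C1(C)C | intermediate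
13 | (1S,3S)-2,2-dimethyl-3-(prop-1-en-2-yl)cyclobutane-1-carboxylic acid (cis) | C=C(C)[C@@H]1C[C@H](C(=O)O)C1(C)C | intermediate
14 | [(1S,3S)-2,2-dimethyl-3-(prop-1-en-2-yl)cyclobutyl]methanol (cis) | C=C(C)[C@@H]1C[C@H](CO)C1(C)C | intermediate
15 | (1S,3S)-1-(iodomethyl)-2,2-dimethyl-3-(prop-1-en-2-yl)cyclobutane (cis) | C=C(C)[C@@H]1C[C@H](CI)C1(C)C | intermediate
16 | 1-tert-butyl 3-(2,2-diphenylethyl) 2-{[(1R,3S)-2,2-dimethyl-3-(prop-1-en-2-yl)cyclobutyl]methyl}propanedioate (both C-2 epimers) | C=C(C)[C@@H]1C[C@H](CC(C(=O)OC(C)(C)C)C(=O)OCC(c2ccccc2)c2ccccc2)C1(C)C | intermediate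
17 | 1-bromo-3-methylbut-2-ene (prenyl bromide) | CC(C)=CCBr | starting material
18 | 1-tert-butyl 3-(2,2-diphenylethyl) (2S)-2-{[(1R,3S)-2,2-dimethyl-3-(prop-1-en-2-yl)cyclobutyl]methyl}-2-(3-methylbut-2-en-1-yl)propanedioate | C=C(C)[C@@H]1C[C@H](C[C@@](C(=O)OC(C)(C)C)(CC=C(C)C)C(=O)OCC(c2ccccc2)c2ccccc2)C1(C)C | intermediate
19 | (2R)-2-{[(1R,3S)-2,2-dimethyl-3-(prop-1-en-2-yl)cyclobutyl]methyl}-3-(2,2-diphenylethoxy)-2-(3-methylbut-2-en-1-yl)-3-oxopropanoic acid | C=C(C)[C@@H]1C[C@H](C[C@@](C(=O)O)(CC=C(C)C)C(=O)OCC(c2ccccc2)c2ccccc2)C1(C)C | intermediate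
20 | 2,2-diphenylethyl (2S)-3-chloro-2-{[(1R,3S)-2,2-dimethyl-3-(prop-1-en-2-yl)cyclobutyl]methyl}-2-(3-methylbut-2-en-1-yl)-3-oxopropanoate | C=C(C)[C@@H]1C[C@H](C[C@@](C(=O)Cl)(CC=C(C)C)C(=O)OCC(c2ccccc2)c2ccccc2)C1(C)C | intermediate
21 | 2,2-diphenylethyl (2R)-2-{[(1R,3S)-2,2-dimethyl-3-(prop-1-en-2-yl)cyclobutyl]methyl}-4-[(2R,3S)-2,3-dimethyl-4-oxo-3,4-dihydro-2H-pyran-6-yl]-2-(3-methylbut-2-en-1-yl)-3-oxobutanoate | C=C(C)[C@@H]1C[C@H](C[C@@](C(=O)CC2=CC(=O)[C@@H](C)[C@@H](C)O2)(CC=C(C)C)C(=O)OCC(c3ccccc3)c3ccccc3)C1(C)C | intermediate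
22 | (2R,3S,6R)-6-{[(1R,3S)-2,2-dimethyl-3-(prop-1-en-2-yl)cyclobutyl]methyl}-4-hydroxy-2,3-dimethyl-6-(3-methylbut-2-en-1-yl)-2H-chromene-5,7(3H,6H)-dione (cis-2,3-dimethyl; C-8 unsubstituted) | C=C(C)[C@@H]1C[C@H](C[C@@]2(CC=C(C)C)C(=O)C3=C(O)[C@@H](C)[C@@H](C)OC3=CC2=O)C1(C)C | intermediate
23 | (E)-cinnamaldehyde | O=C/C=C/c1ccccc1 | starting material
24 | enol δ-lactone of 25: the propanoic acid carboxyl closed on O-7 as an (S)-4-phenyl-3,4-dihydropyran-2-one ring fused across C-7/C-8, C-4 and C-5 as ketones, all other centres as in 22 | C=C(C)[C@@H]1C[C@H](C[C@@]2(CC=C(C)C)C(=O)C3=C(O[C@H](C)[C@H](C)C3=O)C4=C2OC(=O)C[C@H]4c2ccccc2)C1(C)C | intermediate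
25 | (3S)-3-[(2R,3S,6R)-6-{[(1R,3S)-2,2-dimethyl-3-(prop-1-en-2-yl)cyclobutyl]methyl}-4-hydroxy-2,3-dimethyl-6-(3-methylbut-2-en-1-yl)-5,7-dioxo-3,5,6,7-tetrahydro-2H-chromen-8-yl]-3-phenylpropanoic acid (CNP0328119.1) | C=C(C)[C@@H]1C[C@H](C[C@@]2(CC=C(C)C)C(=O)C3=C(O)[C@@H](C)[C@@H](C)OC3=C([C@@H](CC(=O)O)c3ccccc3)C2=O)C1(C)C | target

**Count**
Total steps: 14. Longest linear sequence: 9 steps (steps 6 to 14, from verbenone).

**Steps most likely to fail**

Step 13. The base may enolise C-3 instead of the methyl group (epimerising the cis pair or opening ring A by β-elimination), the dienolate may be acylated on oxygen by the hindered chloride, or ring closure may stall at the neopentyl-type ester. The fallback sets out from 19 and 7 and comes back at 22; it makes the two bonds separately, with an aldehyde as electrophile and soft enolisation. Acid chloride 20 (from 19) would be reduced with LiAlH(OtBu)3 at −78 °C to 2,2-diphenylethyl (2R)-2-{[(1R,3S)-2,2-dimethyl-3-(prop-1-en-2-yl)cyclobutyl]methyl}-2-formyl-5-methylhex-4-enoate F1. Pyranone 7 would be converted with TBSOTf and Et3N into tert-butyl{[(2R,3S)-2,3-dimethyl-6-methylidene-3,6-dihydro-2H-pyran-4-yl]oxy}dimethylsilane F2. A vinylogous Mukaiyama aldol reaction of the two (BF3·OEt2, CH2Cl2, −78 °C) would give 2,2-diphenylethyl (2R)-2-{[(1R,3S)-2,2-dimethyl-3-(prop-1-en-2-yl)cyclobutyl]methyl}-4-[(2R,3S)-2,3-dimethyl-4-oxo-3,4-dihydro-2H-pyran-6-yl]-3-hydroxy-2-(3-methylbut-2-en-1-yl)butanoate F3 as carbinol epimers. Dess–Martin oxidation would give 21, now isolated, and KOtBu in THF at 0 → 25 °C would close it to 22.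

Step 11. The ion pair of a malonate with so large an α-substituent may be poorly organised, so that the faces of the enolate are not told apart and C-6 epimers form. The fallback sets out from 16 and comes back at 19; it replaces catalyst control by separation of diastereomers, which the fixed cyclobutane centres make possible. Alkylation of 16 with 17 using NaH in THF would give 18 together with its epimer, 1-tert-butyl 3-(2,2-diphenylethyl) (2R)-2-{[(1R,3S)-2,2-dimethyl-3-(prop-1-en-2-yl)cyclobutyl]methyl}-2-(3-methylbut-2-en-1-yl)propanedioate F4. Cleavage as in step 12 would give 19 and (2S)-2-{[(1R,3S)-2,2-dimethyl-3-(prop-1-en-2-yl)cyclobutyl]methyl}-3-(2,2-diphenylethoxy)-2-(3-methylbut-2-en-1-yl)-3-oxopropanoic acid F5. These would be separated by fractional crystallisation of their (R)-1-phenylethylammonium salts or by preparative chromatography, and 19 would go on to step 13.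

Step 14. C–C bond formation at the hindered C-8 may be slow, so that the acyl azolium is diverted by O-acylation and hydrolysis, or the facial control may be incomplete on this bulky enol. The fallback sets out from 22 and 23 and comes back at 24; it uses iminium instead of acyl azolium activation and adjusts the oxidation level afterwards. With (S)-2-[diphenyl(trimethylsilyloxy)methyl]pyrrolidine (20 mol%) and benzoic acid in CH2Cl2, 22 would add to 23 to give the lactol F6, the hemiacetal analogue of 24 with a 2-hydroxy-(4S)-4-phenyl-3,4-dihydro-2H-pyran ring fused at O-7/C-8 (both anomers). Oxidation with PhI(OAc)2 and catalytic 2,2,6,6-tetramethylpiperidin-1-oxyl would give 24, which water and iPr2NEt would open to 25 as in step 14.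

**Further compounds**
F1 | step 13 | 2,2-diphenylethyl (2R)-2-{[(1R,3S)-2,2-dimethyl-3-(prop-1-en-2-yl)cyclobutyl]methyl}-2-formyl-5-methylhex-4-enoate | C=C(C)[C@@H]1C[C@H](C[C@@](C=O)(CC=C(C)C)C(=O)OCC(c2ccccc2)c2ccccc2)C1(C)C
F2 | step 13 | tert-butyl{[(2R,3S)-2,3-dimethyl-6-methylidene-3,6-dihydro-2H-pyran-4-yl]oxy}dimethylsilane | C=C1C=C(O[Si](C)(C)C(C)(C)C)[C@@H](C)[C@@H](C)O1
F3 | step 13 | 2,2-diphenylethyl (2R)-2-{[(1R,3S)-2,2-dimethyl-3-(prop-1-en-2-yl)cyclobutyl]methyl}-4-[(2R,3S)-2,3-dimethyl-4-oxo-3,4-dihydro-2H-pyran-6-yl]-3-hydroxy-2-(3-methylbut-2-en-1-yl)butanoate (carbinol epimers) | C=C(C)[C@@H]1C[C@H](C[C@@](C(O)CC2=CC(=O)[C@@H](C)[C@@H](C)O2)(CC=C(C)C)C(=O)OCC(c3ccccc3)c3ccccc3)C1(C)C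
F4 | step 11 | 1-tert-butyl 3-(2,2-diphenylethyl) (2R)-2-{[(1R,3S)-2,2-dimethyl-3-(prop-1-en-2-yl)cyclobutyl]methyl}-2-(3-methylbut-2-en-1-yl)propanedioate | C=C(C)[C@@H]1C[C@H](C[C@](C(=O)OC(C)(C)C)(CC=C(C)C)C(=O)OCC(c2ccccc2)c2ccccc2)C1(C)C
F5 | step 11 | (2S)-2-{[(1R,3S)-2,2-dimethyl-3-(prop-1-en-2-yl)cyclobutyl]methyl}-3-(2,2-diphenylethoxy)-2-(3-methylbut-2-en-1-yl)-3-oxopropanoic acid | C=C(C)[C@@H]1C[C@H](C[C@](C(=O)O)(CC=C(C)C)C(=O)OCC(c2ccccc2)c2ccccc2)C1(C)C
F6 | step 14 | lactol analogue of 24 (hemiacetal carbon in place of the lactone carbonyl, both anomers; benzylic carbon S) | C=C(C)[C@@H]1C[C@H](C[C@@]2(CC=C(C)C)C(=O)C3=C(O[C@H](C)[C@H](C)C3=O)C4=C2OC(O)C[C@H]4c2ccccc2)C1(C)C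
A1 | direct plan | (4S)-5,7-dihydroxy-4-phenyl-3,4-dihydro-2H-chromen-2-one | O=C1C[C@@H](c2ccccc2)c2c(O)cc(O)cc2O1
A2 | direct plan | (4S)-5,7-dihydroxy-8-[(2E)-2-methylbut-2-enoyl]-4-phenyl-3,4-dihydro-2H-chromen-2-one | C/C=C(\C)C(=O)c1c(O)cc(O)c2c1OC(=O)C[C@H]2c1ccccc1
A3 | direct plan | (1S,3S)-2,2-dimethyl-3-(prop-1-en-2-yl)cyclobutane-1-carbaldehyde | C=C(C)[C@@H]1C[C@H](C=O)C1(C)C
A4 | direct plan | (4S)-6-{[(1R,3S)-2,2-dimethyl-3-(prop-1-en-2-yl)cyclobutyl]methyl}-5,7-dihydroxy-8-[(2E)-2-methylbut-2-enoyl]-4-phenyl-3,4-dihydro-2H-chromen-2-one | C/C=C(\C)C(=O)c1c(O)c(C[C@H]2C[C@@H](C(C)=C)C2(C)C)c(O)c2c1OC(=O)C[C@H]2c1ccccc1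
A5 | direct plan | (4S,6S)-6-{[(1R,3S)-2,2-dimethyl-3-(prop-1-en-2-yl)cyclobutyl]methyl}-7-hydroxy-8-[(2E)-2-methylbut-2-enoyl]-6-(3-methylbut-2-en-1-yl)-4-phenyl-3,4-dihydro-2H-chromene-2,5(6H)-dione | C/C=C(\C)C(=O)C1=C(O)[C@](CC=C(C)C)(C[C@H]2C[C@@H](C(C)=C)C2(C)C)C(=O)C2=C1OC(=O)C[C@H]2c1ccccc1
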